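**Retrosynthetic overview**

1. The last C–C bond is C4–C1′ (tertiary carbinol carbon of the six-membered ring to the first triene carbon). The complete lower half, lithiated at C1′ and carrying its cyclopentenone amide as an N,O-dianion, adds to the C4 carbonyl of an epoxy-quinone mono-ketal that already bears the upper dienamide; ketal hydrolysis then ends the synthesis.
2. Enabling feature: C4 of the cyclohexenone ring is a former quinone carbonyl. With C1 held as a dimethyl ketal it is the only free C=O, and the cis-fused C5–O–C6 oxirane shields one ring face, so attack anti to it gives the required syn hydroxy-epoxide. In the five-membered ring the amide N–H and the enol O–H form one vinylogous-acid unit that is inert once doubly deprotonated.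
3. Upper half: HWE dienoate → acid → anilide of 2,5-dimethoxyaniline → oxidative dearomatisation to the quinone mono-ketal → asymmetric phase-transfer epoxidation.
4. Lower half: glutaconaldehyde salt → 5-bromodienal → Wittig → bromotrienoic acid → amide with 2-amino-3-hydroxycyclopentenone (from cyclopentane-1,3-dione by nitrosation and hydrogenation).
5. Ring order: the cyclohexane and cyclopentane rings are bought; the six-membered carbocycle comes from the benzene ring (step 4), then the oxirane is closed (step 5); no ring is formed later.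

Key step: step 12

Numbering used below for the six-membered ring: C1 = carbonyl (or ketal) carbon, C2 = N-bearing carbon, C3 = CH, C4 = carbinol (or ketone) carbon, C5/C6 = oxirane carbons; C1′–C7′ = lower chain from the ring to the amide carbonyl.

Assumption: the route is written for the cinchona-derived N-benzyl ammonium salt that gives the (5S,6R)-oxirane. Glutaconaldehyde potassium salt and triphenylphosphine dibromide are taken as commercial.

**Route**

Step 1
Reactants: 1 cyclohexanecarbaldehyde; 2 triethyl 4-phosphonocrotonate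
Product: 3 ethyl (2E,4E)-5-cyclohexylpenta-2,4-dienoate
Conditions: LiHMDS, THF, −78 °C → rt
Reagents that add atoms: none
Why: Horner–Wadsworth–Emmons olefination with the vinylogous phosphonate anion, which reacts at its α-carbon and, as a stabilised reagent, should give the (2E,4E)-dienoate.

Step 2
Reactants: 3 ethyl (2E,4E)-5-cyclohexylpenta-2,4-dienoate
Product: 4 (2E,4E)-5-cyclohexylpenta-2,4-dienoic acid
Conditions: LiOH·H2O, THF/MeOH/H2O, rt; then 1 M HCl
Reagents that add atoms: lithium hydroxide, [Li+].[OH-]
Why: Saponification (acyl–oxygen ester hydrolysis) that leaves the conjugated diene untouched.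

Step 3
Reactants: 4 (2E,4E)-5-cyclohexylpenta-2,4-dienoic acid; 5 2,5-dimethoxyaniline
Product: 7 (2E,4E)-5-cyclohexyl-N-(2,5-dimethoxyphenyl)penta-2,4-dienamide, via acid chloride 6 (not isolated)
Conditions: (COCl)2, cat. DMF, CH2Cl2, 0 °C → rt; then 5, Et3N, CH2Cl2, 0 °C → rt
Reagents that add atoms: none
Why: Acid chloride formation followed by Schotten–Baumann-type N-acylation of the electron-rich aniline.

Step 4
Reactants: 7 (2E,4E)-5-cyclohexyl-N-(2,5-dimethoxyphenyl)penta-2,4-dienamide
Product: 8 (2E,4E)-5-cyclohexyl-N-(6,6-dimethoxy-3-oxocyclohexa-1,4-dien-1-yl)penta-2,4-dienamide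
Conditions: PhI(OAc)2, MeOH, 0 °C → rt; aq. NaHCO3 work-up
Reagents that add atoms: methanol, CO; water, O
Why: Hypervalent-iodine oxidative dearomatisation of the p-dimethoxy anilide, in which methanol is captured at the methoxy-bearing carbon ortho to nitrogen and the other methoxy-bearing carbon (para to that one) is hydrolysed to the carbonyl, giving the p-quinone mono-ketal as a vinylogous amide.

Step 5
Reactants: 8 (2E,4E)-5-cyclohexyl-N-(6,6-dimethoxy-3-oxocyclohexa-1,4-dien-1-yl)penta-2,4-dienamide
Product: 9 (2E,4E)-5-cyclohexyl-N-[(1S,6R)-5,5-dimethoxy-2-oxo-7-oxabicyclo[4.1.0]hept-3-en-4-yl]penta-2,4-dienamide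
Conditions: t-BuOOH, aq. NaOH (cat.), N-benzylcinchonidinium or N-benzylcinchoninium chloride (10 mol%; the pseudo-enantiomer that delivers 9), toluene, 0 °C → rt
Reagents that add atoms: tert-butyl hydroperoxide, CC(C)(C)OO
Why: Weitz–Scheffer nucleophilic epoxidation under chiral phase-transfer catalysis, in which the ion-paired peroxide anion adds to C6 of the only electrophilic alkene (the other is a deactivated vinylogous amide) from one enantiotopic face and ring closure sets C5 and C6 together as the cis-fused (5S,6R)-oxirane.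

Step 6
Reactants: 10 glutaconaldehyde potassium salt
Product: 11 (2E,4E)-5-bromopenta-2,4-dienal
Conditions: Ph3PBr2, CH2Cl2, 0 °C → rt, dark
Reagents that add atoms: triphenylphosphine dibromide, BrP(Br)(c1ccccc1)(c1ccccc1)c1ccccc1
Why: Deoxybromination of the vinylogous-acid enolate through an alkoxyphosphonium ion and addition–elimination of bromide (as in the conversion of 1,3-diketones into β-bromo enones), with the (2E,4E)-isomer expected as the thermodynamic product.

Step 7
Reactants: 11 (2E,4E)-5-bromopenta-2,4-dienal; 12 ethyl (triphenylphosphoranylidene)acetate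
Product: 13 ethyl (2E,4E,6E)-7-bromohepta-2,4,6-trienoate
Conditions: CH2Cl2, rt, dark
Reagents that add atoms: none
Why: Wittig olefination with a stabilised ylide, which should form the new C=C bond E-selectively without touching the vinyl bromide.

Step 8
Reactants: 13 ethyl (2E,4E,6E)-7-bromohepta-2,4,6-trienoate
Product: 14 (2E,4E,6E)-7-bromohepta-2,4,6-trienoic acid
Conditions: LiOH, THF/H2O, 0 °C → rt; then 1 M HCl
Reagents that add atoms: lithium hydroxide, [Li+].[OH-]
Why: Mild saponification, to which the vinyl bromide and the triene are inert.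

Step 9
Reactants: 15 cyclopentane-1,3-dione
Product: 16 2-(hydroxyimino)cyclopentane-1,3-dione
Conditions: NaNO2, aq. HCl, 0 °C
Reagents that add atoms: sodium nitrite, [Na+].[O-]N=O
Why: C-Nitrosation of the enol of the cyclic 1,3-dione at C2, followed by tautomerisation to the oxime.

Step 10
Reactants: 16 2-(hydroxyimino)cyclopentane-1,3-dione
Product: 17 2-amino-3-hydroxycyclopent-2-en-1-one hydrochloride
Conditions: H2 (1 atm), 10% Pd/C, HCl, MeOH, rt
Reagents that add atoms: hydrogen chloride, Cl
Why: Catalytic hydrogenation of the oxime to the primary amine, which is trapped as the hydrochloride of its stable enol (vinylogous-acid) tautomer.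

Step 11
Reactants: 14 (2E,4E,6E)-7-bromohepta-2,4,6-trienoic acid; 17 2-amino-3-hydroxycyclopent-2-en-1-one hydrochloride
Product: 19 (2E,4E,6E)-7-bromo-N-(2-hydroxy-5-oxocyclopent-1-en-1-yl)hepta-2,4,6-trienamide, via acid chloride 18 (not isolated)
Conditions: (COCl)2, cat. DMF, CH2Cl2, 0 °C; then 17, Et3N, THF/DMF, −20 °C → rt, dark
Reagents that add atoms: none
Why: Acid chloride formation and N-acylation of the amino-enolone, where any O-acyl isomer should rearrange to the amide by O→N acyl shift.

Step 12
Reactants: 19 (2E,4E,6E)-7-bromo-N-(2-hydroxy-5-oxocyclopent-1-en-1-yl)hepta-2,4,6-trienamide; 9 (2E,4E)-5-cyclohexyl-N-[(1S,6R)-5,5-dimethoxy-2-oxo-7-oxabicyclo[4.1.0]hept-3-en-4-yl]penta-2,4-dienamide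
Product: 21 (2E,4E,6E)-7-[(1S,2R,6R)-4-[(2E,4E)-5-cyclohexylpenta-2,4-dienamido]-2-hydroxy-5,5-dimethoxy-7-oxabicyclo[4.1.0]hept-3-en-2-yl]-N-(2-hydroxy-5-oxocyclopent-1-en-1-yl)hepta-2,4,6-trienamide, via trilithio trienamide 20 (not isolated)
Conditions: 19, MeLi (2 equiv), THF, −78 °C; t-BuLi (2 equiv), −78 °C; then 9 pre-treated with NaH (THF, 0 °C), −78 → −40 °C; aq. NH4Cl
Reagents that add atoms: none
Why: Bromine–lithium exchange on the (E)-bromotriene, run on the preformed N,O-dilithio salt so that the amide and the cyclopentenone of the lower half are masked as amidate and 1,3-diketonate, should give the (1E,3E,5E)-trienyl-lithium 20 with retention of geometry; this adds 1,2 to C4 of 9, the only free carbonyl (C1 is a ketal and the upper amide is present as its sodium amidate). The closest known reaction types are the addition of alkenyl-lithium reagents to epoxy-quinone mono-ketals and the halogen–lithium exchange/carbonyl addition of ω-bromopolyenes. No ring is closed. The one new stereocentre, C4 (R), is controlled by the cis-fused C5–O–C6 oxirane, whose oxygen blocks one face of the flattened enone ring, so that the nucleophile enters anti to it and the new hydroxyl ends up cis to the oxirane oxygen. The step needs chemoselectivity for C4=O over ketal, amidates, diketonate and oxirane, which the anionic masking and the low temperature secure, and retention at C1′, which the configurational stability of alkenyl-lithiums at −78 °C secures. In one operation it joins the two complete, unprotected halves, finishes the C29 skeleton with its all-E triene, and sets the last stereocentre.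

Step 13
Reactants: 21 (2E,4E,6E)-7-[(1S,2R,6R)-4-[(2E,4E)-5-cyclohexylpenta-2,4-dienamido]-2-hydroxy-5,5-dimethoxy-7-oxabicyclo[4.1.0]hept-3-en-2-yl]-N-(2-hydroxy-5-oxocyclopent-1-en-1-yl)hepta-2,4,6-trienamide
Product: 22 (2E,4E,6E)-7-[(1S,2R,6R)-4-[(2E,4E)-5-cyclohexylpenta-2,4-dienamido]-2-hydroxy-5-oxo-7-oxabicyclo[4.1.0]hept-3-en-2-yl]-N-(2-hydroxy-5-oxocyclopent-1-en-1-yl)hepta-2,4,6-trienamide
Conditions: montmorillonite K10, wet CH2Cl2, rt, dark
Reagents that add atoms: water, O
Why: Mild solid-acid hydrolysis of the dimethyl ketal, under conditions expected to leave the tertiary allylic alcohol, the oxirane and both polyenes intact; no stereocentre is touched.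

**Compound list**

1 | cyclohexanecarbaldehyde | O=CC1CCCCC1 | starting material
2 | triethyl 4-phosphonocrotonate | CCOC(=O)/C=C/CP(=O)(OCC)OCC | starting material
3 | ethyl (2E,4E)-5-cyclohexylpenta-2,4-dienoate | CCOC(=O)/C=C/C=C/C1CCCCC1 | intermediate
4 | (2E,4E)-5-cyclohexylpenta-2,4-dienoic acid | OC(=O)/C=C/C=C/C1CCCCC1 | intermediate
5 | 2,5-dimethoxyaniline | COc1ccc(OC)c(N)c1 | starting material
6 | (2E,4E)-5-cyclohexylpenta-2,4-dienoyl chloride | ClC(=O)/C=C/C=C/C1CCCCC1 | intermediate (not isolated)
7 | (2E,4E)-5-cyclohexyl-N-(2,5-dimethoxyphenyl)penta-2,4-dienamide | COc1ccc(OC)c(NC(=O)/C=C/C=C/C2CCCCC2)c1 | intermediate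
8 | (2E,4E)-5-cyclohexyl-N-(6,6-dimethoxy-3-oxocyclohexa-1,4-dien-1-yl)penta-2,4-dienamide | O=C(/C=C/C=C/C1CCCCC1)NC1=CC(=O)C=CC1(OC)OC | intermediate
9 | (2E,4E)-5-cyclohexyl-N-[(1S,6R)-5,5-dimethoxy-2-oxo-7-oxabicyclo[4.1.0]hept-3-en-4-yl]penta-2,4-dienamide | O=C(/C=C/C=C/C1CCCCC1)NC1=CC(=O)[C@H]2O[C@H]2C1(OC)OC | intermediate
10 | glutaconaldehyde potassium salt | [K+].[O-]/C=C/C=C/C=O | starting material
11 | (2E,4E)-5-bromopenta-2,4-dienal | O=C/C=C/C=C/Br | intermediate
12 | ethyl (triphenylphosphoranylidene)acetate | CCOC(=O)C=P(c1ccccc1)(c1ccccc1)c1ccccc1 | starting material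
13 | ethyl (2E,4E,6E)-7-bromohepta-2,4,6-trienoate | CCOC(=O)/C=C/C=C/C=C/Br | intermediate
14 | (2E,4E,6E)-7-bromohepta-2,4,6-trienoic acid | OC(=O)/C=C/C=C/C=C/Br | intermediate
15 | cyclopentane-1,3-dione | O=C1CCC(=O)C1 | starting material
16 | 2-(hydroxyimino)cyclopentane-1,3-dione | O=C1CCC(=O)C1=NO | intermediate
17 | 2-amino-3-hydroxycyclopent-2-en-1-one hydrochloride | NC1=C(O)CCC1=O.Cl | intermediate
18 | (2E,4E,6E)-7-bromohepta-2,4,6-trienoyl chloride | ClC(=O)/C=C/C=C/C=C/Br | intermediate (not isolated)
19 | (2E,4E,6E)-7-bromo-N-(2-hydroxy-5-oxocyclopent-1-en-1-yl)hepta-2,4,6-trienamide | Br/C=C/C=C/C=C/C(=O)NC1=C(O)CCC1=O | intermediate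
20 | N,O-dilithio (2E,4E,6E)-7-lithio-N-(2-hydroxy-5-oxocyclopent-1-en-1-yl)hepta-2,4,6-trienamide | [Li]/C=C/C=C/C=C/C(=O)N([Li])C1=C(O[Li])CCC1=O | intermediate (not isolated)
21 | C1 dimethyl ketal of the target (4R,5S,6R; OH cis to the oxirane oxygen) | O=C(/C=C/C=C/C1CCCCC1)NC1=C[C@](O)(/C=C/C=C/C=C/C(=O)NC2=C(O)CCC2=O)[C@H]2O[C@H]2C1(OC)OC | intermediate
22 | (2E,4E,6E)-7-[(1S,2R,6R)-4-[(2E,4E)-5-cyclohexylpenta-2,4-dienamido]-2-hydroxy-5-oxo-7-oxabicyclo[4.1.0]hept-3-en-2-yl]-N-(2-hydroxy-5-oxocyclopent-1-en-1-yl)hepta-2,4,6-trienamide | O=C(/C=C/C=C/C1CCCCC1)NC1=C[C@](O)(/C=C/C=C/C=C/C(=O)NC2=C(O)CCC2=O)[C@H]2O[C@H]2C1=O | target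

**Step count and risks**

Total step count: 13. Longest linear sequence: 7 steps (1, 2, 3, 4, 5, 12, 13).

Steps most likely to fail:

Step 12 (key step). Proton transfer within or between the polyanionic aggregates, or their low solubility, may quench the trienyl-lithium before it reaches the carbonyl, or the exchange may stay incomplete. The fallback builds the chain in two stages so that only a small, excess-tolerant alkenyl-lithium has to add to the ketone. Setting out from 9, (E)-2-(tributylstannyl)vinyl-lithium F1 (from (E)-1,2-bis(tributylstannyl)ethene and n-BuLi, THF, −78 °C) would add to C4 under the same facial control to give vinylstannane carbinol F2. In parallel, 11 would be oxidised (Pinnick: NaClO2, NaH2PO4, 2-methyl-2-butene) to (2E,4E)-5-bromopenta-2,4-dienoic acid F3, converted into (2E,4E)-5-bromopenta-2,4-dienoyl chloride F4 and coupled with 17 to the bromodienamide F5. Stille coupling of F2 with F5 (Pd catalyst, DMF, rt) would form the C2′–C3′ bond and come back to the route at 21.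

Step 11. Competing O-acylation or over-acylation of the ambident amino-enolone, and decomposition of the light-sensitive trienoyl chloride, may erode the coupling. The fallback makes the amide bond on a two-carbon unit and the triene by olefination. Setting out from 17, bromoacetyl bromide would give 2-bromo-N-(2-hydroxy-5-oxocyclopent-1-en-1-yl)acetamide F6, triphenylphosphine would give the phosphonium bromide F7, and base (2 equiv) would give the stabilised amide ylide F8. Its Wittig reaction with 11 would come back to the route at 19.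

Step 5. Enantiofacial discrimination in the ion-paired peroxide addition may be low. The fallback obtains the enantiomer by resolution instead of catalysis. Setting out from 8, achiral Weitz–Scheffer epoxidation (t-BuOOH, DBU, CH2Cl2) would give the racemic epoxide F9, which would be separated by preparative chromatography on a chiral stationary phase, coming back to the route at 9.

**Further compounds**

F1 | step 12 | (E)-2-(tributylstannyl)vinyl-lithium | [Li]/C=C/[Sn](CCCC)(CCCC)CCCC
F2 | step 12 | (2E,4E)-5-cyclohexyl-N-[(1S,2S,6R)-2-hydroxy-5,5-dimethoxy-2-[(E)-2-(tributylstannyl)vinyl]-7-oxabicyclo[4.1.0]hept-3-en-4-yl]penta-2,4-dienamide | O=C(/C=C/C=C/C1CCCCC1)NC1=C[C@](O)(/C=C/[Sn](CCCC)(CCCC)CCCC)[C@H]2O[C@H]2C1(OC)OC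
F3 | step 12 | (2E,4E)-5-bromopenta-2,4-dienoic acid | OC(=O)/C=C/C=C/Br
F4 | step 12 | (2E,4E)-5-bromopenta-2,4-dienoyl chloride | ClC(=O)/C=C/C=C/Br
F5 | step 12 | (2E,4E)-5-bromo-N-(2-hydroxy-5-oxocyclopent-1-en-1-yl)penta-2,4-dienamide | Br/C=C/C=C/C(=O)NC1=C(O)CCC1=O
F6 | step 11 | 2-bromo-N-(2-hydroxy-5-oxocyclopent-1-en-1-yl)acetamide | BrCC(=O)NC1=C(O)CCC1=O
F7 | step 11 | {2-[(2-hydroxy-5-oxocyclopent-1-en-1-yl)amino]-2-oxoethyl}triphenylphosphonium bromide | [Br-].O=C(C[P+](c1ccccc1)(c1ccccc1)c1ccccc1)NC1=C(O)CCC1=O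
F8 | step 11 | N-(2-hydroxy-5-oxocyclopent-1-en-1-yl)-2-(triphenylphosphoranylidene)acetamide | O=C(C=P(c1ccccc1)(c1ccccc1)c1ccccc1)NC1=C(O)CCC1=O
F9 | step 5 | racemic (2E,4E)-5-cyclohexyl-N-(5,5-dimethoxy-2-oxo-7-oxabicyclo[4.1.0]hept-3-en-4-yl)penta-2,4-dienamide | O=C(/C=C/C=C/C1CCCCC1)NC1=CC(=O)C2OC2C1(OC)OC
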